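The unbranched C37 acyl chain is cut at C5–C6 and C9–C10. Its CH2 run C6–C9 is carried as the four ring carbons of thiophene, whose two alpha carbons (ring C2 and C5) accept the electrophiles. In one telescoped operation, thiophene is lithiated and alkylated with 1-bromooctacosane (C10–C37), lithiated again at the remaining alpha carbon and acylated with glutaric anhydride (C1–C5), so that all 37 chain carbons are joined in a linear thienyl keto acid. The precursors are therefore only thiophene, a C28 primary bromide and a C5 cyclic anhydride. Carbonyl removal, reductive excision of sulfur and esterification of tyrosol's primary hydroxyl (benzene ring untouched) finish the target.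

Key step: step 2

Remark: the acyl residue is taken as unbranched heptatriacontanoyl (C1 = ester carbonyl, C37 = terminal methyl; C28 from the bromide + 4 ring carbons + C5 from the anhydride = C37). The target has no stereocentre and no double-bond geometry, so no step has stereochemistry to control.

Step 1
Reactants: 1 1-octacosanol
Product: 2 1-bromooctacosane
Conditions: PBr3 (0.5 equiv), toluene, 90 °C; aq. NaHCO3 wash
Reagents that add atoms: phosphorus tribromide, BrP(Br)Br
Why: Deoxybromination of a primary fatty alcohol with PBr3 runs through a bromophosphite ester that bromide displaces in an SN2 step, and a primary centre offers no rearrangement and little elimination.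

Step 2
Reactants: 3 thiophene; 2 1-bromooctacosane; 4 glutaric anhydride
Product: 9 5-(5-octacosylthiophen-2-yl)-5-oxopentanoic acid, via 2-thienyllithium 5 (not isolated), via 2-octacosylthiophene 6 (not isolated), via 5-octacosyl-2-thienyllithium 7 (not isolated), via lithium keto carboxylate 8 (not isolated)
Conditions: 3 (1.2 equiv), n-BuLi (1.15 equiv), THF, −20 to 0 °C; 2 (1.0 equiv) in warm THF, rt to 50 °C; n-BuLi (1.05 equiv), 0 °C to rt; cannulate into 4 (3 equiv), THF, −78 °C, then to 0 °C; 1 M HCl
Reagents that add atoms: none
Why: n-BuLi removes the proton at ring C2 of 3, the most acidic C–H because it is sp2 and next to sulfur, and the resulting 5 displaces bromide from the primary carbon of 2 in an SN2 reaction that forms C9–C10 and gives 6. The single alpha C–H left in 6 (ring C5) is then metalated to 7, which adds to one carbonyl of 4 and opens the anhydride, forming C5–C6 and giving the keto carboxylate 8 that aqueous HCl protonates to 9. The closest known reaction types are the alpha-lithiation and alkylation of thiophenes with primary alkyl bromides and the addition of aryllithium or aryl Grignard reagents to cyclic anhydrides to give keto acids; only the telescoping is specific to this case. No ring is closed and no stereocentre is created, so neither a closure mode nor a controlling element arises. The step needs 2,5-regiochemistry, secured in both metalations by the large acidity gap between the alpha and beta C–H bonds of thiophene, and single addition to the anhydride, secured by dripping the ambient-temperature solution of 7 into cold excess 4 and by the low electrophilicity of the conjugated thienyl ketone beside a carboxylate in 8. Keeping n-BuLi just below 3 in the first stage and 2 as the limiting component keeps free n-BuLi away from the bromide, and the short keto acid formed from surplus 5 should be lost on recrystallisation of the waxy product.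

Step 3
Reactants: 9 5-(5-octacosylthiophen-2-yl)-5-oxopentanoic acid
Product: 12 5-(5-octacosylthiophen-2-yl)pentanoic acid, via potassium hydrazone carboxylate 10 (not isolated), via potassium thienylpentanoate 11 (not isolated)
Conditions: N2H4·H2O (5 equiv), KOH (4 equiv), diethylene glycol, 130 °C, then distil to 200 °C; aq. HCl
Reagents that add atoms: none
Why: In this Huang-Minlon variant of the Wolff–Kishner reduction the hydrazone 10 of the aryl ketone loses N2 under hot KOH to leave the C5 methylene, thienyl ketones being good substrates and the carboxylate and thiophene ring being inert to base.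

Step 4
Reactants: 12 5-(5-octacosylthiophen-2-yl)pentanoic acid
Product: 13 heptatriacontanoic acid
Conditions: Raney Ni (W-2, ca. 10 weight equiv), H2 (1 atm), EtOH–toluene, reflux; hot filtration, dilute HCl wash
Reagents that add atoms: none
Why: Raney nickel reductive desulfurisation cleaves both C–S bonds by hydrogenolysis and saturates the resulting four-carbon unit on the hydrogen-loaded metal, turning the ring carbons into the C6–C9 methylenes of an acid that has no other reducible group.

Step 5
Reactants: 13 heptatriacontanoic acid; 14 tyrosol
Product: 15 2-(4-hydroxyphenyl)ethyl heptatriacontanoate (CNP0230173.0)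
Conditions: 14 (3 equiv), p-TsOH·H2O (10 mol%), toluene, reflux, Dean–Stark; water wash
Reagents that add atoms: none
Why: Fischer esterification with azeotropic water removal should acylate only the primary aliphatic hydroxyl of 14, because phenols are poor nucleophiles toward protonated carboxylic acids and aryl esters are disfavoured at equilibrium, so water is the only co-product and the excess diol is washed out.

Compound list
1 | 1-octacosanol | CCCCCCCCCCCCCCCCCCCCCCCCCCCCO | starting material
2 | 1-bromooctacosane | CCCCCCCCCCCCCCCCCCCCCCCCCCCCBr | intermediate
3 | thiophene | c1ccsc1 | starting material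
4 | glutaric anhydride | O=C1CCCC(=O)O1 | starting material
5 | 2-thienyllithium (thiophen-2-yllithium; formed in the flask) | [Li]c1cccs1 | intermediate
6 | 2-octacosylthiophene (formed in the flask) | CCCCCCCCCCCCCCCCCCCCCCCCCCCCc1cccs1 | intermediate
7 | 5-octacosyl-2-thienyllithium, (5-octacosylthiophen-2-yl)lithium (formed in the flask) | [Li]c1ccc(CCCCCCCCCCCCCCCCCCCCCCCCCCCC)s1 | intermediate
8 | lithium keto carboxylate, lithium 5-(5-octacosylthiophen-2-yl)-5-oxopentanoate (formed in the flask) | CCCCCCCCCCCCCCCCCCCCCCCCCCCCc1ccc(s1)C(=O)CCCC(=O)[O-].[Li+] | intermediate
9 | 5-(5-octacosylthiophen-2-yl)-5-oxopentanoic acid | CCCCCCCCCCCCCCCCCCCCCCCCCCCCc1ccc(s1)C(=O)CCCC(=O)O | intermediate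
10 | potassium hydrazone carboxylate, potassium 5-hydrazinylidene-5-(5-octacosylthiophen-2-yl)pentanoate (C=N geometry undefined; formed in the flask) | CCCCCCCCCCCCCCCCCCCCCCCCCCCCc1ccc(s1)C(=NN)CCCC(=O)[O-].[K+] | intermediate
11 | potassium thienylpentanoate, potassium 5-(5-octacosylthiophen-2-yl)pentanoate (formed in the flask) | CCCCCCCCCCCCCCCCCCCCCCCCCCCCc1ccc(CCCCC(=O)[O-])s1.[K+] | intermediate
12 | 5-(5-octacosylthiophen-2-yl)pentanoic acid | CCCCCCCCCCCCCCCCCCCCCCCCCCCCc1ccc(CCCCC(=O)O)s1 | intermediate
13 | heptatriacontanoic acid | CCCCCCCCCCCCCCCCCCCCCCCCCCCCCCCCCCCCC(=O)O | intermediate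
14 | tyrosol, 4-(2-hydroxyethyl)phenol | OCCc1ccc(O)cc1 | starting material
15 | 2-(4-hydroxyphenyl)ethyl heptatriacontanoate | CCCCCCCCCCCCCCCCCCCCCCCCCCCCCCCCCCCCC(=O)OCCc1ccc(O)cc1 | target

Total step count: 5. Longest linear sequence: 5 steps (1 → 2 → 9 → 12 → 13 → 15).

Steps most likely to fail

Step 2. The alkylation may stall if the C28 bromide or 6 crystallises from THF, leaving bromide to be consumed by the second charge of n-BuLi. In the acylation, 7 may be quenched by proton transfer from the alpha-methylene of the new ketone or may add a second time. Fallback: the first stage alone is run and quenched with water so that 2-octacosylthiophene 6 is isolated. Compound 6 is then acylated at its only free alpha position under Friedel–Crafts conditions with methyl 5-chloro-5-oxopentanoate (COC(=O)CCCC(=O)Cl) and SnCl4 in CH2Cl2 at 0 °C to rt, which should give methyl 5-(5-octacosylthiophen-2-yl)-5-oxopentanoate F1. Saponification (KOH, aqueous EtOH–THF, reflux; HCl) brings the sequence back to the route at 9.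

Step 4. Hydrogenolysis of the C–S bonds may stop short, leaving olefinic or sulfur-containing material, and the waxy acid may adsorb strongly on the nickel. Fallback: a sulfur-free assembly of the same acid that sets out from 2. Magnesium insertion (Mg, THF, 55 °C) gives octacosylmagnesium bromide F2. Copper-catalysed sp3–sp3 coupling of F2 with ethyl 9-bromononanoate (CCOC(=O)CCCCCCCCBr) using Li2CuCl4 (3 mol%) in THF–NMP at 0 °C to rt should give ethyl heptatriacontanoate F3. Saponification (KOH, EtOH–toluene, reflux; HCl) returns to the route at 13.

Step 5. Chemoselectivity may erode (acylation of the phenol or double acylation), conversion may stall because the waxy acid and the polar diol share no good solvent, and the diol may self-etherify under acid. Fallback: the phenol is masked beforehand, setting out from 13. Carbodiimide coupling (EDC·HCl, DMAP, CHCl3, 45 °C) with commercial 2-[4-(benzyloxy)phenyl]ethanol (OCCc1ccc(OCc2ccccc2)cc1) should give 2-[4-(benzyloxy)phenyl]ethyl heptatriacontanoate F4. Hydrogenolysis of the benzyl ether (H2, 10% Pd/C, THF–EtOAc, 40 °C) returns to the route at 15.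

Further compounds
F1 | step 2 | methyl 5-(5-octacosylthiophen-2-yl)-5-oxopentanoate | CCCCCCCCCCCCCCCCCCCCCCCCCCCCc1ccc(s1)C(=O)CCCC(=O)OC
F2 | step 4 | octacosylmagnesium bromide | CCCCCCCCCCCCCCCCCCCCCCCCCCCC[Mg]Br
F3 | step 4 | ethyl heptatriacontanoate | CCCCCCCCCCCCCCCCCCCCCCCCCCCCCCCCCCCCC(=O)OCC
F4 | step 5 | 2-[4-(benzyloxy)phenyl]ethyl heptatriacontanoate | CCCCCCCCCCCCCCCCCCCCCCCCCCCCCCCCCCCCC(=O)OCCc1ccc(OCc2ccccc2)cc1
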